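The constants are hidden here, so you start from a ratio of charges.

| flask | starting material | protic impurity | temperature | remark | time |
|---|---|---|---|---|---|
| Wednesday's | 0.26 M | 0.13 M | 5 °C | run made earlier |  |
| ash | 0.13 M | 0.130 M |  | at 5 °C throughout | 30 h |
| elm | 0.13 M | 0.130 M |  | at 5 °C until 6.0 h, from then on at 35 °C | 30 h |

Wednesday's run (percent of the starting material charged)

| time / h | target / % |
|---|---|
| 1.33 | 9.7 |
| 2.50 | 11.3 |
| 4.00 | 15.0 |
| 5.00 | 14.8 |
| 6.00 | 15.7 |
| 8.00 | 17.7 |
| 10.0 | 18.7 |

(each reading ± 0.5 percentage points)

- a species is counted by the starting material in it: one side product counts as two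
- steps under discussion: starting material -> target; other conformer -> isomer of the product; starting material <-> other conformer; target <-> isomer of the product; starting material + target -> side product; starting material + protic impurity -> quenched substrate
- in a conversion other conformer counts as not yet reacted
- the earlier runs do not show what temperature does; that part of a forecast is a guess

1. the flask that ends with the higher amount of target, in percent of the starting material charged, or "neither" when 2 percentage points or less lies between them (ash / elm / neither)
2. final target, as a percentage of the starting material charged, in ash
3. final target, as a percentage of the starting material charged, in elm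

In the quench of starting material by protic impurity, the rate per molecule of starting material scales with c(protic impurity). The steps to target and to other conformer carry no such factor. So compare each flask with Wednesday's run by the quench ratio ρ:

ρ = c(protic impurity) / c(protic impurity, Wednesday's) = 0.130 M / 0.13 M = 1.00

ρ = 1 is the zero of this scale: at the start the quench competes as it did on Wednesday's. Ash sits at that zero, so I read ash off Wednesday's curve, although its charge of starting material is half of Wednesday's. Its last reading is 18.7%. Adding the last rise once more gives my own figure:

2 × 18.7% − 17.7% = 19.7%

Is one number enough? No. Elm has the same ρ and is ash until 6.0 h, so ρ cannot separate them. The warming must do that, and its effect is a guess.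

The forecast says elm, with 23% in ash, which is higher than my figure, and 30% in elm. Its ground for elm: “warming should release the conformer pool quickly”.

The flasks give elm as the higher: 21.1% in ash and 38.7% in elm, which is 8.7 percentage points above the forecast for elm.

    starting material → target (k = 0.00240 min⁻¹, Ea = 81.0 kJ mol⁻¹)
    other conformer → isomer of the product (k = 0.00181 min⁻¹, Ea = 101 kJ mol⁻¹)
    starting material ⇌ other conformer (K = 1.59, k = 0.0122 min⁻¹, Ea = 78.0 kJ mol⁻¹, ΔH = −12.0 kJ mol⁻¹)
    target ⇌ isomer of the product (K = 1.60, k = 0.00119 min⁻¹, Ea = 88.0 kJ mol⁻¹, ΔH = −25.0 kJ mol⁻¹)
    starting material + target → side product (k = 0.0150 L mol⁻¹ min⁻¹, Ea = 53.0 kJ mol⁻¹)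
    starting material + protic impurity → quenched substrate (k = 0.0320 L mol⁻¹ min⁻¹, Ea = 59.0 kJ mol⁻¹)
    (constants at 5 °C)

At 1.42 h in elm, the quench uses starting material at 0.28 of the rate of the forward step alone into other conformer, so it runs slower than that forward step. At ρ = 1.00, elm ends with 35.2% quenched substrate. Changing only the amount of starting material from Wednesday's run, which keeps ρ at 1.00, gives 19.7% target at the time of its last reading, against 18.9% in Wednesday's run without the scatter. A neighbour of elm charged with 0.33 M protic impurity has ρ = 2.54. It ends with 62.0% quenched substrate and 23.2% target.

(The numbers in the tables were generated by integration from invented constants; noise was put on by code.)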